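**Leftover partner.** I began with what remained of the coupling partner. If each unit of isomer of the product A takes one unit of it, the gamma run held 0.532 of the substrate charge at its last reading, down from 1.1. So I asked how strongly the rate follows partner, since the summer flask receives its partner slowly.

| setting | theta | beta | gamma | summer | winter | dawn |
|---|---|---|---|---|---|---|
| substrate | 20 mM | 20 mM | 20 mM | 20 mM | 20 mM | 20 mM (fed, over 12 h) |
| coupling partner | 1.1 equiv | 1.1 equiv | 1.1 equiv | 1.10 equiv (fed, over 12 h) | 1.10 equiv | 1.10 equiv |
| capture agent | 20 mM | 13 mM | 30 mM | 20.0 mM | 20.0 mM | 20.0 mM |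
| remark | run made earlier | run made earlier | run made earlier | all else is in the flask from the start; the feed brings no volume worth counting | everything together at the start | all else is in the flask from the start; the feed brings no volume worth counting |
| time |  |  |  | 15 h | 15 h | 15 h |

| run | time / h | isomer of the product A / % | target / % |
|---|---|---|---|
| theta | 1.33 | 8.3 | 0 |
| theta | 2.50 | 16.9 | 0 |
| theta | 4.00 | 26.8 | 0.8 |
| theta | 5.00 | 29.7 | 1.3 |
| theta | 6.00 | 35.4 | 1.0 |
| theta | 8.00 | 44.1 | 0.8 |
| theta | 10.0 | 50.0 | 0 |
| beta | 1.00 | 8.1 | 2.7 |
| beta | 1.33 | 10.7 | 0 |
| beta | 2.00 | 13.1 | 0.1 |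
| beta | 3.00 | 19.1 | 0.4 |
| beta | 5.00 | 32.2 | 0 |
| beta | 8.00 | 42.7 | 1.5 |
| beta | 12.0 | 55.6 | 0.8 |
| gamma | 0.667 | 4.8 | 0 |
| gamma | 2.00 | 14.8 | 0 |
| gamma | 3.00 | 22.1 | 0 |
| gamma | 5.00 | 33.2 | 0 |
| gamma | 8.00 | 43.0 | 0.7 |
| gamma | 10.0 | 51.3 | 0.2 |
| gamma | 12.0 | 56.8 | 0 |

(scatter of a reading: 1 percentage point)

- the flask that comes out highest in amount of isomer of the product A, in percent of the substrate charged, or "all alike" when all lie within 1.5 percentage points (summer / winter / dawn / all alike)
- isomer of the product A at the end, in percent of the substrate charged, summer
- isomer of the product A at the end, in percent of the substrate charged, winter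
- isomer of the product A at the end, in percent of the substrate charged, dawn



**Two limits.** The runs overlaid from 13 mM to 30 mM of capture agent (beta 55.6 %, gamma 56.8 %, both at 12.0 h), so I pooled them. Read as first-order decay of substrate, their last readings gave a mean constant of 0.0690 /h, and hence 64.5 % for winter. If partner did not matter, my reckoning put summer at that same figure. If the rate were proportional to partner, the ramp would cost half the feed time, and my reckoning put summer at 46.2 %.

**Reading the drift.** The pooled constant was 0.0773 /h up to the middle readings and 0.0652 /h afterwards, while mean partner, reckoned at one unit per unit of isomer of the product A, fell to 0.726 of its earlier value. The logarithm of the ratio of the constants, divided by the logarithm of that partner ratio, gave 0.529, the apparent order, meaning the power with which the rate follows partner; it carries the scatter of the readings. A linear ramp then counts as a contact time of 10.8 h, shorter than the flask's time, so I expected 52.7 % for summer, which lies between my two limits. For dawn, whose partner stands in the flask from the start, I used plain decay of evenly fed substrate, which gave 44.7 %.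

**The result.** The forecast gave 63 % for summer, 65 % for winter and 46 % for dawn, with winter on top: “Winter is marginally highest, essentially tied with summer.” The flasks gave 51.1 %, 62.7 % and 45.6 %, so winter came out highest.

    substrate ⇌ tight pair (K = 0.0110, k = 0.200 /h)
    tight pair ⇌ loose pair (K = 0.360, k = 32.0 /h)
    coupling partner + tight pair ⇌ target (K = 21.0 /M, k = 1500 /M/h)
    coupling partner + loose pair → isomer of the product A (k = 2600 /M/h)
    capture agent + tight pair → trapped intermediate (k = 4.30 /M/h)
    target ⇌ isomer of the product B (K = 0.380, k = 0.0570 /h)

**Starved neighbour.** My summer figure stood 1.6 percentage points above the flask. I then took dawn with 0.280 equiv of partner, here the limiting reagent. The order 0.529 scaled the constant to 0.0334 /h, and fed decay gave 25.5 %. That flask gave 19.8 %, with 78.5 % of the substrate remaining and 29.2 % of its partner charge left.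

The numbers in the tables come from a simulation for an exercise; scatter was added.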